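**Strategy**

Ring atoms are numbered C1 (CHOAc), C2 (CH2), C3 (CHBr), C4 (CMe2), C5=C6, with the side chain C7 (CHBr)–C8 (CH2Cl) on C6. Everything rests on replacing the neopentyl C3–Br bond by a C3–B bond: C3, next to the C4 quaternary carbon and β to the C1 oxygen, is the β-carbon of a 4,4-dimethylcyclohexa-2,5-dienone. One copper-catalysed enantioselective conjugate borylation sets C3 and at the same time tells the two enones apart, because only C5=C6 carries a substituent on its α-carbon. The precursor is that cross-conjugated dienone, bearing the chiral-pool (S)-CH(OSiR3)CH2Cl chain on C6; boron later relays to C1 and is exchanged for bromine with inversion.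

Key step: step 6

Assumption: the sense of induction of the copper catalyst cannot be assigned with certainty for this dienone; (R,R)-QuinoxP* is written in step 6, and its antipode is to be used if a test run shows the opposite configuration at C3.

**Route**

Step 1
Reactants: 1 ethyl (3S)-4-chloro-3-hydroxybutanoate
Product: 2 ethyl (3S)-3-(tert-butyldiphenylsilyloxy)-4-chlorobutanoate
Conditions: TBDPSCl, imidazole, DMF, rt
Reagents that add atoms: tert-butyl(chloro)diphenylsilane, CC(C)(C)[Si](Cl)(c1ccccc1)c1ccccc1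
Why: Imidazole-mediated silylation of the secondary alcohol leaves the stereocentre untouched, and the diphenylsilyl ether is chosen because it should withstand the acid of step 4 and the later selective cleavage of a triethylsilyl ether.

Step 2
Reactants: 2 ethyl (3S)-3-(tert-butyldiphenylsilyloxy)-4-chlorobutanoate
Product: 3 (3S)-3-(tert-butyldiphenylsilyloxy)-4-chloro-N-methoxy-N-methylbutanamide
Conditions: MeNH(OMe)·HCl, i-PrMgCl, THF, −20 °C
Reagents that add atoms: N,O-dimethylhydroxylamine hydrochloride, CNOC.Cl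
Why: Weinreb amide formation by direct aminolysis of the ester with the chloromagnesium amide is fast at low temperature, where neither β-elimination of the silyloxy group nor attack on the primary chloride should compete.

Step 3
Reactants: 3 (3S)-3-(tert-butyldiphenylsilyloxy)-4-chloro-N-methoxy-N-methylbutanamide, 4 vinylmagnesium bromide
Product: 5 (5S)-5-(tert-butyldiphenylsilyloxy)-6-chlorohex-1-en-3-one
Conditions: THF, 0 °C; inverse quench into cold 1 M HCl
Reagents that add atoms: none
Why: Weinreb ketone synthesis, in which the chelated tetrahedral adduct prevents over-addition and the acidic quench removes the liberated amine before it can add to the vinyl ketone.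

Step 4
Reactants: 5 (5S)-5-(tert-butyldiphenylsilyloxy)-6-chlorohex-1-en-3-one, 6 isobutyraldehyde
Product: 10 2-[(1S)-1-(tert-butyldiphenylsilyloxy)-2-chloroethyl]-4,4-dimethylcyclohex-2-en-1-one, via pyrrolidine enamine 7 (not isolated), via aminodihydropyran adduct 8 (not isolated), via keto aldehyde 9 (not isolated)
Conditions: i-PrCHO (1.5 equiv), pyrrolidine (1.2 equiv), 4 Å MS, PhMe, 0 °C to rt; then 5, rt; aq. AcOH/NaOAc, rt; then TsOH·H2O (cat.), PhH, reflux (Dean–Stark)
Reagents that add atoms: none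
Why: Robinson annulation in its Stork enamine form, in which the enamine adds to the vinyl ketone, buffered hydrolysis frees the 1,5-keto aldehyde and acid-catalysed intramolecular aldol condensation closes the enone; acid is chosen because the weakly basic silyl ether and the CH2Cl-deactivated C7–O bond should resist the β-elimination an enolate would provoke, and C7 is not enolisable.

Step 5
Reactants: 10 2-[(1S)-1-(tert-butyldiphenylsilyloxy)-2-chloroethyl]-4,4-dimethylcyclohex-2-en-1-one
Product: 12 2-[(1S)-1-(tert-butyldiphenylsilyloxy)-2-chloroethyl]-4,4-dimethylcyclohexa-2,5-dien-1-one, via trimethylsilyl dienol ether 11 (not isolated)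
Conditions: TMSOTf, Et3N, CH2Cl2, 0 °C; solvent switch; Pd(OAc)2 (1.05 equiv), MeCN, rt
Reagents that add atoms: none
Why: Saegusa–Ito dehydrogenation, in which soft enolisation can only occur at C2 (C4 is quaternary) and the oxa-π-allyl palladium species from the silyl dienol ether undergoes β-hydride elimination to the cross-conjugated dienone.

Step 6
Reactants: 12 2-[(1S)-1-(tert-butyldiphenylsilyloxy)-2-chloroethyl]-4,4-dimethylcyclohexa-2,5-dien-1-one, 13 bis(pinacolato)diboron
Product: 14 (5R)-2-[(1S)-1-(tert-butyldiphenylsilyloxy)-2-chloroethyl]-4,4-dimethyl-5-(4,4,5,5-tetramethyl-1,3,2-dioxaborolan-2-yl)cyclohex-2-en-1-one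
Conditions: CuCl (5 mol%), (R,R)-QuinoxP* [(R,R)-2,3-bis(tert-butylmethylphosphino)quinoxaline] (6 mol%), NaOtBu (10 mol%), MeOH (2 equiv), THF, 0 °C to rt
Reagents that add atoms: none
Why: CuCl, NaOtBu and the bisphosphine give a ligated monovalent copper alkoxide that undergoes σ-bond metathesis with B2pin2 to a copper boryl species, which adds syn across C2=C3 with boron on C3 and copper on C2, and methanol protonates the resulting copper enolate and regenerates the copper alkoxide. The closest known reaction type is the copper–bisphosphine-catalysed enantioselective β-borylation of cyclic enones, including β-substituted cyclohexenones, and conjugate additions to 4,4-dimethylcyclohexadienone show that a β-carbon beside this quaternary centre is accessible. No ring is closed and no skeletal bond is formed. The single new stereocentre, C3 (R), is set by the chiral ligand on copper, since the two faces of the C2=C3 bond differ only through the remote C7 centre. Site selectivity between the two enones is needed and should be secured by the C6 side chain, which makes the C5=C6 enone α-branched and shielded so that borylcupration there is much slower, while one equivalent of B2pin2 prevents a second addition. The primary chloride should survive because the alkoxide is present only in catalytic amount, whereas copper-mediated borylation of alkyl halides consumes base stoichiometrically.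

Step 7
Reactants: 14 (5R)-2-[(1S)-1-(tert-butyldiphenylsilyloxy)-2-chloroethyl]-4,4-dimethyl-5-(4,4,5,5-tetramethyl-1,3,2-dioxaborolan-2-yl)cyclohex-2-en-1-one
Product: 15 (1S,5R)-2-[(1S)-1-(tert-butyldiphenylsilyloxy)-2-chloroethyl]-4,4-dimethyl-5-(4,4,5,5-tetramethyl-1,3,2-dioxaborolan-2-yl)cyclohex-2-en-1-ol
Conditions: NaBH4, CeCl3·7H2O, MeOH, −78 °C
Reagents that add atoms: none
Why: Luche reduction should give clean 1,2-reduction of the enone, with hydride entering anti to the C3 boryl substituent so that the new C1 hydroxyl (1S) lies cis to boron.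

Step 8
Reactants: 15 (1S,5R)-2-[(1S)-1-(tert-butyldiphenylsilyloxy)-2-chloroethyl]-4,4-dimethyl-5-(4,4,5,5-tetramethyl-1,3,2-dioxaborolan-2-yl)cyclohex-2-en-1-ol
Product: 16 triethyl{[(1S,5R)-2-[(1S)-1-(tert-butyldiphenylsilyloxy)-2-chloroethyl]-4,4-dimethyl-5-(4,4,5,5-tetramethyl-1,3,2-dioxaborolan-2-yl)cyclohex-2-en-1-yl]oxy}silane
Conditions: TESCl, imidazole, DMF, 0 °C to rt
Reagents that add atoms: chlorotriethylsilane, CC[Si](Cl)(CC)CC
Why: Standard silylation masks the hydroxyl as a triethylsilyl ether that tolerates the aryllithium of step 9 and can later be removed without touching the tert-butyldiphenylsilyl ether.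

Step 9
Reactants: 16 triethyl{[(1S,5R)-2-[(1S)-1-(tert-butyldiphenylsilyloxy)-2-chloroethyl]-4,4-dimethyl-5-(4,4,5,5-tetramethyl-1,3,2-dioxaborolan-2-yl)cyclohex-2-en-1-yl]oxy}silane
Product: 18 triethyl{[(1S,5S)-5-bromo-2-[(1S)-1-(tert-butyldiphenylsilyloxy)-2-chloroethyl]-4,4-dimethylcyclohex-2-en-1-yl]oxy}silane, via lithium aryl boronate complex 17 (not isolated)
Conditions: 3,5-(CF3)2C6H3Br, n-BuLi, THF, −78 °C; then 16, −78 °C; then NBS, −78 °C to rt
Reagents that add atoms: N-bromosuccinimide, O=C1CCC(=O)N1Br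
Why: Stereoinvertive electrophilic bromination of a secondary alkyl boronate complex, in which the electron-poor aryllithium turns the pinacol boronate into a nucleophilic ate complex that N-bromosuccinimide attacks at carbon from the side opposite boron, so the (S)-configured C3–Br bond forms without any nucleophilic substitution at the neopentyl centre.

Step 10
Reactants: 18 triethyl{[(1S,5S)-5-bromo-2-[(1S)-1-(tert-butyldiphenylsilyloxy)-2-chloroethyl]-4,4-dimethylcyclohex-2-en-1-yl]oxy}silane
Product: 19 (1S,5S)-5-bromo-2-[(1S)-1-(tert-butyldiphenylsilyloxy)-2-chloroethyl]-4,4-dimethylcyclohex-2-en-1-ol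
Conditions: PPTS (cat.), MeOH/CH2Cl2, 0 °C to rt
Reagents that add atoms: none
Why: Mild acid-catalysed methanolysis should remove the triethylsilyl ether selectively, the bulkier tert-butyldiphenylsilyl ether and both halides being inert.

Step 11
Reactants: 19 (1S,5S)-5-bromo-2-[(1S)-1-(tert-butyldiphenylsilyloxy)-2-chloroethyl]-4,4-dimethylcyclohex-2-en-1-ol
Product: 20 (1R,5S)-5-bromo-2-[(1S)-1-(tert-butyldiphenylsilyloxy)-2-chloroethyl]-4,4-dimethylcyclohex-2-en-1-yl acetate
Conditions: PPh3, DIAD, AcOH, PhMe, 0 °C to rt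
Reagents that add atoms: acetic acid, CC(=O)O
Why: Mitsunobu reaction, in which acetate displaces the C1 alkoxyphosphonium ion with inversion to give the (1R) acetate cis to bromine, the SN2' position C5 being shielded by the C4 gem-dimethyl group.

Step 12
Reactants: 20 (1R,5S)-5-bromo-2-[(1S)-1-(tert-butyldiphenylsilyloxy)-2-chloroethyl]-4,4-dimethylcyclohex-2-en-1-yl acetate
Product: 21 (1R,5S)-5-bromo-2-[(1S)-2-chloro-1-hydroxyethyl]-4,4-dimethylcyclohex-2-en-1-yl acetate
Conditions: HF·pyridine, THF/pyridine, 0 °C to rt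
Reagents that add atoms: none
Why: Fluoride cleaves the Si–O bond in an acidic medium, so no C7 alkoxide forms that could close an epoxide onto C8 or accept the C1 acetyl group.

Step 13
Reactants: 21 (1R,5S)-5-bromo-2-[(1S)-2-chloro-1-hydroxyethyl]-4,4-dimethylcyclohex-2-en-1-yl acetate
Product: 22 (1R,5S)-5-bromo-2-[(1R)-1-bromo-2-chloroethyl]-4,4-dimethylcyclohex-2-en-1-yl acetate
Conditions: CBr4, PPh3, CH2Cl2, 0 °C
Reagents that add atoms: carbon tetrabromide, BrC(Br)(Br)Br
Why: Appel reaction, in which bromide displaces the C7 alkoxyphosphonium ion with inversion to give the (R) bromide, while SN2' attack at C5 is blocked by the neighbouring quaternary carbon and ionisation is disfavoured by the adjacent CH2Cl group.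

**Compound list**

1 | ethyl (3S)-4-chloro-3-hydroxybutanoate | CCOC(=O)C[C@H](O)CCl | starting material
2 | ethyl (3S)-3-(tert-butyldiphenylsilyloxy)-4-chlorobutanoate | CCOC(=O)C[C@H](O[Si](c1ccccc1)(c1ccccc1)C(C)(C)C)CCl | intermediate
3 | (3S)-3-(tert-butyldiphenylsilyloxy)-4-chloro-N-methoxy-N-methylbutanamide | CON(C)C(=O)C[C@H](O[Si](c1ccccc1)(c1ccccc1)C(C)(C)C)CCl | intermediate
4 | vinylmagnesium bromide | C=C[Mg]Br | starting material
5 | (5S)-5-(tert-butyldiphenylsilyloxy)-6-chlorohex-1-en-3-one | C=CC(=O)C[C@H](O[Si](c1ccccc1)(c1ccccc1)C(C)(C)C)CCl | intermediate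
6 | isobutyraldehyde (2-methylpropanal) | CC(C)C=O | starting material
7 | 1-(2-methylprop-1-en-1-yl)pyrrolidine | CC(C)=CN1CCCC1 | intermediate
8 | 1-{6-[(2S)-2-(tert-butyldiphenylsilyloxy)-3-chloropropyl]-3,3-dimethyl-3,4-dihydro-2H-pyran-2-yl}pyrrolidine (either configuration at the aminal carbon) | CC1(C)CC=C(C[C@H](O[Si](c2ccccc2)(c2ccccc2)C(C)(C)C)CCl)OC1N1CCCC1 | intermediate
9 | (7S)-7-(tert-butyldiphenylsilyloxy)-8-chloro-2,2-dimethyl-5-oxooctanal | O=CC(C)(C)CCC(=O)C[C@H](O[Si](c1ccccc1)(c1ccccc1)C(C)(C)C)CCl | intermediate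
10 | 2-[(1S)-1-(tert-butyldiphenylsilyloxy)-2-chloroethyl]-4,4-dimethylcyclohex-2-en-1-one | O=C1CCC(C)(C)C=C1[C@H](O[Si](c2ccccc2)(c2ccccc2)C(C)(C)C)CCl | intermediate
11 | tert-butyl{(1S)-2-chloro-1-[3,3-dimethyl-6-(trimethylsilyloxy)cyclohexa-1,5-dien-1-yl]ethoxy}diphenylsilane | C[Si](C)(C)OC1=CCC(C)(C)C=C1[C@H](O[Si](c2ccccc2)(c2ccccc2)C(C)(C)C)CCl | intermediate
12 | 2-[(1S)-1-(tert-butyldiphenylsilyloxy)-2-chloroethyl]-4,4-dimethylcyclohexa-2,5-dien-1-one | O=C1C=CC(C)(C)C=C1[C@H](O[Si](c2ccccc2)(c2ccccc2)C(C)(C)C)CCl | intermediate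
13 | bis(pinacolato)diboron | CC1(C)OB(OC1(C)C)B1OC(C)(C)C(C)(C)O1 | starting material
14 | (5R)-2-[(1S)-1-(tert-butyldiphenylsilyloxy)-2-chloroethyl]-4,4-dimethyl-5-(4,4,5,5-tetramethyl-1,3,2-dioxaborolan-2-yl)cyclohex-2-en-1-one | O=C1C[C@@H](B2OC(C)(C)C(C)(C)O2)C(C)(C)C=C1[C@H](O[Si](c2ccccc2)(c2ccccc2)C(C)(C)C)CCl | intermediate
15 | (1S,5R)-2-[(1S)-1-(tert-butyldiphenylsilyloxy)-2-chloroethyl]-4,4-dimethyl-5-(4,4,5,5-tetramethyl-1,3,2-dioxaborolan-2-yl)cyclohex-2-en-1-ol | O[C@H]1C[C@@H](B2OC(C)(C)C(C)(C)O2)C(C)(C)C=C1[C@H](O[Si](c2ccccc2)(c2ccccc2)C(C)(C)C)CCl | intermediate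
16 | triethyl{[(1S,5R)-2-[(1S)-1-(tert-butyldiphenylsilyloxy)-2-chloroethyl]-4,4-dimethyl-5-(4,4,5,5-tetramethyl-1,3,2-dioxaborolan-2-yl)cyclohex-2-en-1-yl]oxy}silane | CC[Si](CC)(CC)O[C@H]1C[C@@H](B2OC(C)(C)C(C)(C)O2)C(C)(C)C=C1[C@H](O[Si](c2ccccc2)(c2ccccc2)C(C)(C)C)CCl | intermediate
17 | lithium boronate complex of 16 carrying a 3,5-bis(trifluoromethyl)phenyl group on boron (configuration at C3 unchanged) | [Li+].CC[Si](CC)(CC)O[C@H]1C[C@@H]([B-]2(OC(C)(C)C(C)(C)O2)c2cc(C(F)(F)F)cc(C(F)(F)F)c2)C(C)(C)C=C1[C@H](O[Si](c2ccccc2)(c2ccccc2)C(C)(C)C)CCl | intermediate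
18 | triethyl{[(1S,5S)-5-bromo-2-[(1S)-1-(tert-butyldiphenylsilyloxy)-2-chloroethyl]-4,4-dimethylcyclohex-2-en-1-yl]oxy}silane | CC[Si](CC)(CC)O[C@H]1C[C@H](Br)C(C)(C)C=C1[C@H](O[Si](c2ccccc2)(c2ccccc2)C(C)(C)C)CCl | intermediate
19 | (1S,5S)-5-bromo-2-[(1S)-1-(tert-butyldiphenylsilyloxy)-2-chloroethyl]-4,4-dimethylcyclohex-2-en-1-ol | O[C@H]1C[C@H](Br)C(C)(C)C=C1[C@H](O[Si](c2ccccc2)(c2ccccc2)C(C)(C)C)CCl | intermediate
20 | (1R,5S)-5-bromo-2-[(1S)-1-(tert-butyldiphenylsilyloxy)-2-chloroethyl]-4,4-dimethylcyclohex-2-en-1-yl acetate | CC(=O)O[C@@H]1C[C@H](Br)C(C)(C)C=C1[C@H](O[Si](c2ccccc2)(c2ccccc2)C(C)(C)C)CCl | intermediate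
21 | (1R,5S)-5-bromo-2-[(1S)-2-chloro-1-hydroxyethyl]-4,4-dimethylcyclohex-2-en-1-yl acetate | CC(=O)O[C@@H]1C[C@H](Br)C(C)(C)C=C1[C@H](O)CCl | intermediate
22 | (1R,5S)-5-bromo-2-[(1R)-1-bromo-2-chloroethyl]-4,4-dimethylcyclohex-2-en-1-yl acetate | CC(=O)O[C@@H]1C[C@H](Br)C(C)(C)C=C1[C@@H](Br)CCl | target

**Step count and risk**

Total step count: 13 (steps 4 and 5 each run several operations in one sequence without isolation).
Longest linear sequence: 13 steps, from 1 to 22; compounds 4, 6 and 13 enter as single inputs.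

Steps most likely to fail:

1. Step 9. The boronate complex may be oxidised by single-electron transfer so that the configuration at C3 is scrambled. The brominating agent may fail to reach the rear of the C3–B bond beside the C4 quaternary carbon. The ring alkene may be brominated in competition. Fallback, setting out from 16 and returning at 18: the C–B bond would be oxidised with retention (NaBO3·4H2O, THF/H2O) to (1R,5S)-4-[(1S)-1-(tert-butyldiphenylsilyloxy)-2-chloroethyl]-2,2-dimethyl-5-(triethylsilyloxy)cyclohex-3-en-1-ol F1. This would be converted (Tf2O, pyridine, CH2Cl2, −40 °C) into (1R,5S)-4-[(1S)-1-(tert-butyldiphenylsilyloxy)-2-chloroethyl]-2,2-dimethyl-5-(triethylsilyloxy)cyclohex-3-en-1-yl trifluoromethanesulfonate F2. The triflate would be displaced with inversion by Bu4NBr (PhMe, −20 °C to rt) to give 18. SN2 displacement of triflates next to a gem-dimethyl carbon by soft anions is established at C3 of 4,4-dimethyl steroids and triterpenoids.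

2. Step 4. The C7 silyloxy group may be lost by β-elimination from the enolised ketone, which would also erase the stereocentre, or the silyl ether may be cleaved by the acid before the ring closes. Fallback, setting out from 6 and returning at 10, with the ring made first and the side chain attached afterwards:
   - Acid-catalysed annulation of 6 with but-3-en-2-one (H2SO4 cat., then PhH, reflux) would give 4,4-dimethylcyclohex-2-en-1-one F3, which is also an article of commerce.
   - α-Iodination (I2, pyridine, CH2Cl2) would give 2-iodo-4,4-dimethylcyclohex-2-en-1-one F4.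
   - Ketalisation (ethylene glycol, TsOH, PhH, reflux) would give 6-iodo-8,8-dimethyl-1,4-dioxaspiro[4.5]dec-6-ene F5.
   - Iodine–lithium exchange (n-BuLi, THF, −78 °C) and acylation with 2-chloro-N-methoxy-N-methylacetamide would give 2-chloro-1-(8,8-dimethyl-1,4-dioxaspiro[4.5]dec-6-en-6-yl)ethan-1-one F6.
   - CBS reduction ((S)-Me-CBS oxazaborolidine, BH3·SMe2, THF, −20 °C), with the alkenyl group as the larger substituent, should give (1S)-2-chloro-1-(8,8-dimethyl-1,4-dioxaspiro[4.5]dec-6-en-6-yl)ethan-1-ol F7.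
   - Silylation (TBDPSCl, imidazole, DMF) would give tert-butyl[(1S)-2-chloro-1-(8,8-dimethyl-1,4-dioxaspiro[4.5]dec-6-en-6-yl)ethoxy]diphenylsilane F8.
   - Ketal hydrolysis (PPTS, acetone/H2O, 50 °C) would deliver 10.
   
   Here the C7 stereocentre comes from reagent control and no enolisable β-silyloxy ketone is ever formed.

3. Step 11. Activation of the hindered allylic alcohol may be slow, the alkoxyphosphonium ion may eliminate to a cyclohexadiene, or acetylation may occur with retention. Fallback, setting out from 19 and returning at 20, with inversion by oxidation and reduction in place of substitution: Dess–Martin periodinane (NaHCO3, CH2Cl2, 0 °C) would give (5S)-5-bromo-2-[(1S)-1-(tert-butyldiphenylsilyloxy)-2-chloroethyl]-4,4-dimethylcyclohex-2-en-1-one F9, to be handled cold and without amine base. Luche reduction (NaBH4, CeCl3·7H2O, MeOH, −78 °C), with hydride now entering anti to the C3 bromine, should give (1R,5S)-5-bromo-2-[(1S)-1-(tert-butyldiphenylsilyloxy)-2-chloroethyl]-4,4-dimethylcyclohex-2-en-1-ol F10. Acetylation (Ac2O, pyridine, DMAP) would then give 20.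

**Further compounds**

F1 | step 9 | (1R,5S)-4-[(1S)-1-(tert-butyldiphenylsilyloxy)-2-chloroethyl]-2,2-dimethyl-5-(triethylsilyloxy)cyclohex-3-en-1-ol | CC[Si](CC)(CC)O[C@H]1C[C@@H](O)C(C)(C)C=C1[C@H](O[Si](c2ccccc2)(c2ccccc2)C(C)(C)C)CCl
F2 | step 9 | (1R,5S)-4-[(1S)-1-(tert-butyldiphenylsilyloxy)-2-chloroethyl]-2,2-dimethyl-5-(triethylsilyloxy)cyclohex-3-en-1-yl trifluoromethanesulfonate | CC[Si](CC)(CC)O[C@H]1C[C@@H](OS(=O)(=O)C(F)(F)F)C(C)(C)C=C1[C@H](O[Si](c2ccccc2)(c2ccccc2)C(C)(C)C)CCl
F3 | step 4 | 4,4-dimethylcyclohex-2-en-1-one | CC1(C)CCC(=O)C=C1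
F4 | step 4 | 2-iodo-4,4-dimethylcyclohex-2-en-1-one | CC1(C)CCC(=O)C(I)=C1
F5 | step 4 | 6-iodo-8,8-dimethyl-1,4-dioxaspiro[4.5]dec-6-ene | CC1(C)CCC2(OCCO2)C(I)=C1
F6 | step 4 | 2-chloro-1-(8,8-dimethyl-1,4-dioxaspiro[4.5]dec-6-en-6-yl)ethan-1-one | CC1(C)CCC2(OCCO2)C(=C1)C(=O)CCl
F7 | step 4 | (1S)-2-chloro-1-(8,8-dimethyl-1,4-dioxaspiro[4.5]dec-6-en-6-yl)ethan-1-ol | CC1(C)CCC2(OCCO2)C(=C1)[C@H](O)CCl
F8 | step 4 | tert-butyl[(1S)-2-chloro-1-(8,8-dimethyl-1,4-dioxaspiro[4.5]dec-6-en-6-yl)ethoxy]diphenylsilane | CC1(C)CCC2(OCCO2)C(=C1)[C@H](O[Si](c3ccccc3)(c3ccccc3)C(C)(C)C)CCl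
F9 | step 11 | (5S)-5-bromo-2-[(1S)-1-(tert-butyldiphenylsilyloxy)-2-chloroethyl]-4,4-dimethylcyclohex-2-en-1-one | O=C1C[C@H](Br)C(C)(C)C=C1[C@H](O[Si](c2ccccc2)(c2ccccc2)C(C)(C)C)CCl
F10 | step 11 | (1R,5S)-5-bromo-2-[(1S)-1-(tert-butyldiphenylsilyloxy)-2-chloroethyl]-4,4-dimethylcyclohex-2-en-1-ol | O[C@@H]1C[C@H](Br)C(C)(C)C=C1[C@H](O[Si](c2ccccc2)(c2ccccc2)C(C)(C)C)CCl
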